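**Plan**

- Target ring numbering used below: C1 (O-tigloyl, next to C6), C2 (=CH), C3 (=C–CH2OH), C4 (O-tigloyl), C5 (OAc), C6 (iPr). The retrosynthesis cuts C3–CH2OH (to C3–Br), the three acyl C–O bonds, and then both ring bonds of C3 (C2–C3 and C3–C4) at once. This removes C3 as a carbene carbon and leaves a cyclopentene C2=C4 that carries O–C1, iPr–C6 and O–C5.
- Enabling feature: C3 is a substituted sp2 carbon between the vinylic C2–H and the oxygenated sp3 C4, which is the product pattern of the electrocyclic opening of a ring-fused gem-dibromocyclopropane. C4–O and C5–O are cis, so an ester on O5 can deliver the C4 oxygen through a five-membered acyloxonium ring. The O–C(iPr)–O triad C1/C6/C5 is the substitution pattern of a Piancatelli cyclopentenone.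
- Forward order: furfural → furylcarbinol → cyclopentenone (five-membered carbocycle C1, C2, C4, C5, C6) → trans-diol → silyl differentiation → CBr2 adduct → six-membered ring by silver-promoted ring expansion with transfer of the tiglate from O5 to O4 → acetate on O5, tiglate on O1, CH2OH on C3.
- Stereochemistry: C5/C6 trans from the conrotatory 4π closure of the Piancatelli step; absolute configuration from a lipase resolution; C1 from hydroxyl-directed hydride delivery (1,3-anti to O5, cis to iPr); C4 from the cis-fused dioxolanylium ring in the ring expansion.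

Key step: step 9

Assumption: the lipase is taken to acylate the (4R,5S)-enantiomer of 4 faster (the isopropyl-bearing C5 acting as the large group in the usual size model for lipases), so that (4S,5R)-5 is recovered; if the sense proves opposite, the acetate fraction is deacetylated with the same lipase in buffer and gives the same compound 5.

**Step 1**
Reactants: 1 furfural; 2 isopropylmagnesium chloride
Product: 3 rac-1-(furan-2-yl)-2-methylpropan-1-ol
Conditions: THF, −20 → 0 °C; aq. NH4Cl
Reagents that add atoms: none
Why: Grignard addition to the aldehyde gives the furylcarbinol; its stereocentre is irrelevant because it is lost in step 2.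

**Step 2**
Reactants: 3 rac-1-(furan-2-yl)-2-methylpropan-1-ol
Product: 4 rac-trans-4-hydroxy-5-isopropylcyclopent-2-en-1-one
Conditions: ZnCl2 (2 equiv), 1,4-dioxane–H2O 1:1, pH 5–6, reflux
Reagents that add atoms: water (O)
Why: Piancatelli rearrangement, in which ionisation of the carbinol, attack of water at C5 of the furan, ring opening and conrotatory 4π electrocyclisation of the 1,4-dihydroxypentadienyl cation give the 4-hydroxy-5-alkylcyclopentenone with OH and iPr trans (future C5–O and C6–iPr).

**Step 3**
Reactants: 4 rac-trans-4-hydroxy-5-isopropylcyclopent-2-en-1-one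
Product: 5 (4S,5R)-4-hydroxy-5-isopropylcyclopent-2-en-1-one (recovered slow-reacting enantiomer)
Conditions: immobilised Burkholderia cepacia lipase, vinyl acetate (3 equiv), MTBE, 30 °C, stopped a little beyond half conversion; chromatography
Reagents that add atoms: none
Why: Lipase-catalysed kinetic resolution by enantioselective transesterification of a secondary carbinol whose two flanking groups differ clearly in size should leave the (4S,5R)-alcohol, which fixes the absolute configuration of C5 and C6.

**Step 4**
Reactants: 5 (4S,5R)-4-hydroxy-5-isopropylcyclopent-2-en-1-one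
Product: 6 (1S,3S)-2-isopropylcyclopent-4-ene-1,3-diol
Conditions: Me4NBH(OAc)3 (4 equiv), MeCN–AcOH 1:1, −30 → −10 °C
Reagents that add atoms: none
Why: Hydroxyl-directed triacetoxyborohydride reduction (Evans–Saksena) delivers hydride from the boron bound to the C4 oxygen to the carbonyl face syn to that oxygen, which is also the face anti to iPr, so the new carbinol (future C1) should be 1,3-anti to the existing OH and cis to iPr.

**Step 5**
Reactants: 6 (1S,3S)-2-isopropylcyclopent-4-ene-1,3-diol
Product: 8 tert-butyl{[(1S,4S,5R)-5-isopropyl-4-(triethylsilyloxy)cyclopent-2-en-1-yl]oxy}dimethylsilane, via mono-TES ether 7 (not isolated)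
Conditions: TESCl (1.05 equiv), imidazole (1.2 equiv), CH2Cl2, −40 °C; then 2,6-lutidine (3 equiv), TBSOTf (1.5 equiv), −40 → 0 °C
Reagents that add atoms: chlorotriethylsilane (CC[Si](Cl)(CC)CC); tert-butyldimethylsilyl trifluoromethanesulfonate (CC(C)(C)[Si](C)(C)OS(=O)(=O)C(F)(F)F)
Why: Sequential silylation in one pot, in which the hydroxyl trans to the vicinal iPr (future O5) is the less hindered and should take the TES group first, after which the shielded hydroxyl cis to iPr (future O1) is capped with the more reactive silyl triflate; no stereocentre is touched.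

**Step 6**
Reactants: 8 tert-butyl{[(1S,4S,5R)-5-isopropyl-4-(triethylsilyloxy)cyclopent-2-en-1-yl]oxy}dimethylsilane
Product: 9 6,6-dibromo-2-(tert-butyldimethylsilyloxy)-3-isopropyl-4-(triethylsilyloxy)bicyclo[3.1.0]hexane (CBr2 bridge anti to OTBS and iPr as the expected main facial isomer)
Conditions: CHBr3 (5 equiv), 50% aq. NaOH, BnEt3NCl (10 mol%), CH2Cl2, 0 °C → rt, vigorous stirring
Reagents that add atoms: bromoform (BrC(Br)Br)
Why: Phase-transfer dibromocarbene addition to the only alkene is stereospecifically cis and should prefer the face anti to OTBS and iPr, but the facial outcome does not matter because both isomers open to the same allyl cation in step 9.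

**Step 7**
Reactants: 9 6,6-dibromo-2-(tert-butyldimethylsilyloxy)-3-isopropyl-4-(triethylsilyloxy)bicyclo[3.1.0]hexane
Product: 10 6,6-dibromo-4-(tert-butyldimethylsilyloxy)-3-isopropylbicyclo[3.1.0]hexan-2-ol (OH trans to iPr)
Conditions: PPTS (0.2 equiv), MeOH–CH2Cl2 1:1, 0 °C → rt
Reagents that add atoms: none
Why: Acid-catalysed methanolysis removes the secondary TES ether selectively in the presence of the hindered secondary TBS ether, and the gem-dibromocyclopropane is inert to these conditions.

**Step 8**
Reactants: 10 6,6-dibromo-4-(tert-butyldimethylsilyloxy)-3-isopropylbicyclo[3.1.0]hexan-2-ol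
Product: 11 6,6-dibromo-4-(tert-butyldimethylsilyloxy)-3-isopropylbicyclo[3.1.0]hexan-2-yl (E)-2-methylbut-2-enoate
Conditions: tiglic acid, 2,4,6-trichlorobenzoyl chloride, Et3N, toluene, rt; then 10, DMAP, rt → 40 °C
Reagents that add atoms: tiglic acid (C/C=C(\C)C(=O)O)
Why: Yamaguchi esterification through the mixed anhydride avoids the vinylketene pathway that deconjugates enoyl chlorides; the tiglate is introduced only after the carbene step because its alkene would compete for dibromocarbene, and it is the internal nucleophile of step 9.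

**Step 9**
Reactants: 11 6,6-dibromo-4-(tert-butyldimethylsilyloxy)-3-isopropylbicyclo[3.1.0]hexan-2-yl (E)-2-methylbut-2-enoate
Product: 14 (1R,4R,5R,6R)-3-bromo-1-(tert-butyldimethylsilyloxy)-5-hydroxy-6-isopropylcyclohex-2-en-4-yl (E)-2-methylbut-2-enoate, via 2-bromocyclohexenyl cation 12 (not isolated), via cis-fused dioxolanylium ion 13 (not isolated)
Conditions: AgBF4 (1.5 equiv), 2,6-di-tert-butyl-4-methylpyridine (1.5 equiv), CH2Cl2, 0 °C → rt, dark; then THF–H2O, 0 °C
Reagents that add atoms: water (O)
Why: Silver(I) removes the endo bromide while the internal cyclopropane bond opens in a thermally allowed disrotatory two-electron electrocyclic process, so the five-membered ring grows by one carbon into the 2-bromocyclohexenyl cation 12 (both facial isomers of 11 give the same cation); the closest known reaction type is the silver-promoted ring expansion of 6,6-dibromobicyclo[3.1.0]hexanes with capture by oxygen nucleophiles. The only ring closed is the transient 1,3-dioxolan-2-ylium ring of 13, formed by 5-exo-trig attack of the tiglate carbonyl oxygen on the allyl terminus C4 (neighbouring-group participation). The new stereocentre C4 is controlled by this ring, which can only be cis-fused, so the C4–O bond forms on the face of the C5–O bond. The step needs regioselectivity between the two allyl termini, and this is secured because only O5 carries an acyl group (O1 is a non-participating silyl ether) and the dioxolanylium ion is formed before water is admitted. Water then adds to the cationic carbon of 13 and the orthoacid should collapse, following the known stereoelectronic preference of ring-fused orthoacids, to the pseudoaxial ester and the equatorial alcohol. O4 is held pseudoaxial by allylic 1,2-strain with the vinylic bromine and by the equatorial iPr, so the tiglate should end on O4 and O5–H is freed.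

**Step 10**
Reactants: 14 (1R,4R,5R,6R)-3-bromo-1-(tert-butyldimethylsilyloxy)-5-hydroxy-6-isopropylcyclohex-2-en-4-yl (E)-2-methylbut-2-enoate
Product: 15 (1R,4R,5R,6R)-5-acetoxy-3-bromo-1-(tert-butyldimethylsilyloxy)-6-isopropylcyclohex-2-en-4-yl (E)-2-methylbut-2-enoate
Conditions: Ac2O (3 equiv), pyridine, DMAP (0.1 equiv), CH2Cl2, 0 °C → rt
Reagents that add atoms: acetic anhydride (CC(=O)OC(C)=O)
Why: DMAP-catalysed acetylation of the equatorial C5 hydroxyl is fast and is run directly after step 9 so that the C4 tiglate has no time to migrate back.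

**Step 11**
Reactants: 15 (1R,4R,5R,6R)-5-acetoxy-3-bromo-1-(tert-butyldimethylsilyloxy)-6-isopropylcyclohex-2-en-4-yl (E)-2-methylbut-2-enoate
Product: 16 (1R,4R,5R,6S)-5-acetoxy-3-bromo-1-hydroxy-6-isopropylcyclohex-2-en-4-yl (E)-2-methylbut-2-enoate
Conditions: HF·pyridine, pyridine–THF, 0 °C → rt
Reagents that add atoms: none
Why: Buffered fluoride cleavage of the TBS ether leaves the esters and the vinyl bromide untouched, and the freed C1–OH is 1,3-trans to the C5 acetate, so acyl migration to it is geometrically impossible.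

**Step 12**
Reactants: 16 (1R,4R,5R,6S)-5-acetoxy-3-bromo-1-hydroxy-6-isopropylcyclohex-2-en-4-yl (E)-2-methylbut-2-enoate
Product: 17 (1R,4R,5R,6S)-5-acetoxy-3-bromo-6-isopropylcyclohex-2-ene-1,4-diyl bis[(E)-2-methylbut-2-enoate]
Conditions: tiglic acid, 2,4,6-trichlorobenzoyl chloride, Et3N, toluene, rt; then 16, DMAP, rt → 50 °C
Reagents that add atoms: tiglic acid (C/C=C(\C)C(=O)O)
Why: Yamaguchi esterification is the standard way to acylate a hindered secondary allylic alcohol with tiglic acid, and the (E)-acid is the stable geometrical isomer, so no E/Z erosion is expected.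

**Step 13**
Reactants: 17 (1R,4R,5R,6S)-5-acetoxy-3-bromo-6-isopropylcyclohex-2-ene-1,4-diyl bis[(E)-2-methylbut-2-enoate]
Product: 18 (1S,4S,5R,6S)-5-acetoxy-3-(hydroxymethyl)-6-isopropylcyclohex-2-ene-1,4-diyl bis[(E)-2-methylbut-2-enoate]
Conditions: Bu3SnCH2OH (1.5 equiv), Pd(PPh3)4 (10 mol%), 1,4-dioxane (degassed), 80–90 °C
Reagents that add atoms: (tributylstannyl)methanol (OC[Sn](CCCC)(CCCC)CCCC)
Why: Stille hydroxymethylation of the alkenyl bromide runs under neutral conditions; oxidative addition into the C(sp2)–Br bond should outrun ionisation of the hindered secondary allylic tiglates, and no base is present that could move an acyl group to the new primary hydroxyl.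

**Compound list**

(9–11: main facial isomer shown; 14–17 carry target numbering.)

1 | furfural | O=Cc1ccco1 | starting material
2 | isopropylmagnesium chloride | CC(C)[Mg]Cl | starting material
3 | rac-1-(furan-2-yl)-2-methylpropan-1-ol | CC(C)C(O)c1ccco1 | intermediate
4 | rac-trans-4-hydroxy-5-isopropylcyclopent-2-en-1-one, 1:1 (4S,5R)/(4R,5S) | O=C1C=C[C@H](O)[C@H]1C(C)C.O=C1C=C[C@@H](O)[C@@H]1C(C)C | intermediate
5 | (4S,5R)-4-hydroxy-5-isopropylcyclopent-2-en-1-one | O=C1C=C[C@H](O)[C@H]1C(C)C | intermediate
6 | (1S,3S)-2-isopropylcyclopent-4-ene-1,3-diol (trans-diol, one OH cis and one trans to iPr) | O[C@H]1C=C[C@H](O)C1C(C)C | intermediate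
7 | (1S,4S,5S)-5-isopropyl-4-(triethylsilyloxy)cyclopent-2-en-1-ol (OH cis to iPr) | O[C@H]1C=C[C@H](O[Si](CC)(CC)CC)[C@H]1C(C)C | intermediate (not isolated)
8 | tert-butyl{[(1S,4S,5R)-5-isopropyl-4-(triethylsilyloxy)cyclopent-2-en-1-yl]oxy}dimethylsilane (OTBS cis, OTES trans to iPr) | CC(C)(C)[Si](C)(C)O[C@H]1C=C[C@H](O[Si](CC)(CC)CC)[C@H]1C(C)C | intermediate
9 | 6,6-dibromo-2-(tert-butyldimethylsilyloxy)-3-isopropyl-4-(triethylsilyloxy)bicyclo[3.1.0]hexane (OTBS cis to iPr, OTES trans to iPr, CBr2 bridge anti to OTBS) | CC(C)(C)[Si](C)(C)O[C@H]1[C@@H]2C(Br)(Br)[C@@H]2[C@H](O[Si](CC)(CC)CC)[C@H]1C(C)C | intermediate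
10 | 6,6-dibromo-4-(tert-butyldimethylsilyloxy)-3-isopropylbicyclo[3.1.0]hexan-2-ol (OH trans to iPr) | CC(C)(C)[Si](C)(C)O[C@H]1[C@@H]2C(Br)(Br)[C@@H]2[C@H](O)[C@H]1C(C)C | intermediate
11 | 6,6-dibromo-4-(tert-butyldimethylsilyloxy)-3-isopropylbicyclo[3.1.0]hexan-2-yl (E)-2-methylbut-2-enoate | CC(C)(C)[Si](C)(C)O[C@H]1[C@@H]2C(Br)(Br)[C@@H]2[C@H](OC(=O)/C(C)=C/C)[C@H]1C(C)C | intermediate
12 | 2-bromocyclohexenyl (allyl) cation with 1-OTBS, 5-O-tigloyl and 6-iPr, tetrafluoroborate | CC(C)(C)[Si](C)(C)O[C@H]1C=C(Br)[CH+][C@H](OC(=O)/C(C)=C/C)[C@H]1C(C)C.F[B-](F)(F)F | intermediate (not isolated)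
13 | cis-fused 2-[(E)-but-2-en-2-yl]-1,3-dioxolan-2-ylium ion spanning O4/O5, tetrafluoroborate | CC(C)(C)[Si](C)(C)O[C@H]1C=C(Br)[C@@H]2OC(/C(C)=C/C)=[O+][C@@H]2[C@H]1C(C)C.F[B-](F)(F)F | intermediate (not isolated)
14 | (1R,4R,5R,6R)-3-bromo-1-(tert-butyldimethylsilyloxy)-5-hydroxy-6-isopropylcyclohex-2-en-4-yl (E)-2-methylbut-2-enoate | CC(C)(C)[Si](C)(C)O[C@H]1C=C(Br)[C@H](OC(=O)/C(C)=C/C)[C@H](O)[C@H]1C(C)C | intermediate
15 | (1R,4R,5R,6R)-5-acetoxy-3-bromo-1-(tert-butyldimethylsilyloxy)-6-isopropylcyclohex-2-en-4-yl (E)-2-methylbut-2-enoate | CC(C)(C)[Si](C)(C)O[C@H]1C=C(Br)[C@H](OC(=O)/C(C)=C/C)[C@H](OC(C)=O)[C@H]1C(C)C | intermediate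
16 | (1R,4R,5R,6S)-5-acetoxy-3-bromo-1-hydroxy-6-isopropylcyclohex-2-en-4-yl (E)-2-methylbut-2-enoate | O[C@H]1C=C(Br)[C@H](OC(=O)/C(C)=C/C)[C@H](OC(C)=O)[C@H]1C(C)C | intermediate
17 | (1R,4R,5R,6S)-5-acetoxy-3-bromo-6-isopropylcyclohex-2-ene-1,4-diyl bis[(E)-2-methylbut-2-enoate] | C/C=C(\C)C(=O)O[C@H]1C=C(Br)[C@H](OC(=O)/C(C)=C/C)[C@H](OC(C)=O)[C@H]1C(C)C | intermediate
18 | (1S,4S,5R,6S)-5-acetoxy-3-(hydroxymethyl)-6-isopropylcyclohex-2-ene-1,4-diyl bis[(E)-2-methylbut-2-enoate] | C/C=C(\C)C(=O)O[C@H]1C=C(CO)[C@H](OC(=O)/C(C)=C/C)[C@H](OC(C)=O)[C@H]1C(C)C | target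

Total step count: 13. Longest linear sequence: 13 steps (fully linear from furfural).

**Steps most likely to fail**

Step 9. Ionisation may be slow because both carbons next to the allyl termini carry electron-withdrawing oxygen. The orthoacid may also collapse the other way, or the acyl group may migrate afterwards, so that the tiglate ends on O5 instead of O4. The TBS ether may be lost under the acid set free. The fallback avoids acyl transfer altogether and sets out from alcohol 10. Boc2O/DMAP gives the tert-butyl carbonate of 10 F1. The same silver-promoted ring expansion, now with carbonate participation and loss of the tert-butyl group, gives the cis-fused cyclic carbonate at O4/O5 F2. K2CO3 in methanol gives the cis-4,5-diol F3. Its dibutylstannylene acetal (Bu2SnO, toluene, reflux, then AcCl at 0 °C) is acylated at the equatorial O5 to give the 5-acetate 4-alcohol F4. Yamaguchi tigloylation of the remaining C4–OH then gives 15, where the route is rejoined.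

Step 3. Acylation of a carbinol next to an isopropyl-bearing carbon may be slow or poorly enantioselective, and the sense may be opposite to the one assumed. The fallback sets out from racemate 4. Reduction as in step 4 gives the racemic trans-diol F5. Esterification with (S)-O-methylmandelic acid (DCC, DMAP) gives two diastereomeric diesters, the bis-mandelate of the (1S,3S)-diol F6 and the bis-mandelate of the (1R,3R)-diol F7. These are separated by chromatography or crystallisation and assigned by the usual NMR anisotropy analysis. Methanolysis of the (1S,3S)-diester with K2CO3 in methanol gives diol 6, where the route is rejoined.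

Step 13. Pd(0) may ionise the allylic tiglates (π-allyl formation leading to elimination or epimerisation) in competition with oxidative addition into C–Br, and at 80–90 °C the C4 tigloyl group may migrate to the new primary hydroxyl. The fallback sets out from bromide 17 and uses a Nozaki–Hiyama–Kishi coupling with formaldehyde (CrCl2 in excess, NiCl2 catalytic, paraformaldehyde, DMF–DMSO, rt), which involves no palladium and no heating and gives target 18 directly.

**Further compounds**

F1 | step 9 | tert-butyl carbonate of 10: 6,6-dibromo-4-(tert-butyldimethylsilyloxy)-3-isopropylbicyclo[3.1.0]hexan-2-yl tert-butyl carbonate | CC(C)(C)[Si](C)(C)O[C@H]1[C@@H]2C(Br)(Br)[C@@H]2[C@H](OC(=O)OC(C)(C)C)[C@H]1C(C)C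
F2 | step 9 | cis-fused cyclic carbonate of 3-bromo-1-(tert-butyldimethylsilyloxy)-6-isopropylcyclohex-2-ene-4,5-diol | CC(C)(C)[Si](C)(C)O[C@H]1C=C(Br)[C@@H]2OC(=O)O[C@@H]2[C@H]1C(C)C
F3 | step 9 | 3-bromo-1-(tert-butyldimethylsilyloxy)-6-isopropylcyclohex-2-ene-4,5-diol (cis-diol, ring configured as in the target) | CC(C)(C)[Si](C)(C)O[C@H]1C=C(Br)[C@H](O)[C@H](O)[C@H]1C(C)C
F4 | step 9 | 3-bromo-1-(tert-butyldimethylsilyloxy)-4-hydroxy-6-isopropylcyclohex-2-en-5-yl acetate | CC(C)(C)[Si](C)(C)O[C@H]1C=C(Br)[C@H](O)[C@H](OC(C)=O)[C@H]1C(C)C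
F5 | step 3 | rac-trans-2-isopropylcyclopent-4-ene-1,3-diol, 1:1 (1S,3S)/(1R,3R) | O[C@H]1C=C[C@H](O)C1C(C)C.O[C@@H]1C=C[C@@H](O)C1C(C)C
F6 | step 3 | (1S,3S)-2-isopropylcyclopent-4-ene-1,3-diyl bis[(S)-2-methoxy-2-phenylacetate] | CO[C@H](C(=O)O[C@H]1C=C[C@H](OC(=O)[C@@H](OC)c2ccccc2)C1C(C)C)c1ccccc1
F7 | step 3 | (1R,3R)-2-isopropylcyclopent-4-ene-1,3-diyl bis[(S)-2-methoxy-2-phenylacetate] | CO[C@H](C(=O)O[C@@H]1C=C[C@@H](OC(=O)[C@@H](OC)c2ccccc2)C1C(C)C)c1ccccc1
F0 | step 13 | none | none
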